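**Retrosynthetic overview**

1. Names used: ring A is the resorcinol ring fused only to the seven-membered ring; ring B is the arene fused to both the seven-membered ring and the dihydrofuran; ring C is the 2-hydroxyphenyl ring that carries the olefin; ring D is the benzo ring of the east dihydrobenzofuran. Ca and Cc are the seven-ring CH groups carrying the 4-hydroxyphenyl group and ring C; Cb is the CH shared by the seven-membered ring and the dihydrofuran; Cd is the O–CH(aryl) carbon.
2. The Z-olefin comes last: Heck coupling of the unprotected bromo tetracycle 33 with the unprotected east vinyl dihydrobenzofuran 12 gives the E isomer 34, and E→Z photoisomerisation gives the target. All methyl ethers are cleaved before the stilbene exists, because the east stilbene/resorcinol unit cyclises under acid.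
3. Key disconnection: the Cb–Cd bond of the tricycle's dihydrofuran, made by rhodium-carbene 1,5-C–H insertion. The enabling feature is that Cb is a diaryl methine flanked by rings A and B and ortho to the ring B ether oxygen; it is traced back to a dibenzosuberone carbonyl (hydrazone → diaryl carbene) whose ring B neighbour carries ArO–CH2–(4-methoxyphenyl).
4. Seven-membered ring: Friedel–Crafts closure of the Ca–ring A bond by acid opening of a temporary dihydrobenzofuran (ring C oxygen–Ca bond, absent from the target). That temporary ring is made enantioselectively by the same type of C–H insertion and fixes Cc.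
5. Order of ring formation: east dihydrofuran (step 4) → temporary dihydrofuran (step 10) → seven-membered ring with cleavage of the temporary ring (step 13) → dihydrofuran of the tricycle (step 18, last ring).

Key step: step 18

Assumption: Rh2(R-PTAD)4, dirhodium tetrakis[(R)-(1-adamantyl)(N-phthalimido)acetate], is taken to give the (3R) dihydrobenzofuran in step 10; if the sense of induction is the opposite, the catalyst is exchanged for its antipode in that step. Steps 4 and 18 each use whichever enantiomer of Rh2(PTAD)4 furnishes the drawn product.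

**Route**

Step 1
Reactants: 1 1-bromo-3,5-dimethoxybenzene; 2 3,5-dimethoxybenzoyl chloride
Product: 4 (2-bromo-6-hydroxy-4-methoxyphenyl)(3,5-dimethoxyphenyl)methanone, via tetramethoxy ketone 3 (not isolated)
Conditions: AlCl3, CH2Cl2, 0 °C → rt; then BCl3, −78 → 0 °C; aq. HCl
Reagents that add atoms: 3,5-dimethoxybenzoyl chloride (compound 2), COc1cc(cc(OC)c1)C(Cl)=O
Why: Friedel–Crafts acylation should go to C2 of 1 (para to one methoxy group, the site between the two methoxy groups being more hindered), and BCl3 then cleaves only the methyl ether that chelates to the new ketone (chelation-controlled ortho-demethylation).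

Step 2
Reactants: 4 (2-bromo-6-hydroxy-4-methoxyphenyl)(3,5-dimethoxyphenyl)methanone; 5 4-methoxybenzyl chloride
Product: 6 {2-bromo-4-methoxy-6-[(4-methoxyphenyl)methoxy]phenyl}(3,5-dimethoxyphenyl)methanone
Conditions: K2CO3, NaI (cat.), DMF, 60 °C
Reagents that add atoms: 4-methoxybenzyl chloride (compound 5), COc1ccc(CCl)cc1
Why: Williamson etherification of the hydrogen-bonded phenol, helped by iodide catalysis, installs the ArO–CH2–Ar unit needed for C–H insertion.

Step 3
Reactants: 6 {2-bromo-4-methoxy-6-[(4-methoxyphenyl)methoxy]phenyl}(3,5-dimethoxyphenyl)methanone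
Product: 7 hydrazone of 6
Conditions: N2H4·H2O (excess), AcOH (cat.), n-BuOH, 110 °C
Reagents that add atoms: hydrazine (as monohydrate), NN
Why: Acid-catalysed hydrazone condensation of a hindered diaryl ketone needs heat and excess hydrazine; aryl bromide and ethers are inert.

Step 4
Reactants: 7 hydrazone of 6
Product: 9 (2R,3S)-4-bromo-3-(3,5-dimethoxyphenyl)-6-methoxy-2-(4-methoxyphenyl)-2,3-dihydro-1-benzofuran (2,3-cis), via diaryldiazomethane 8 (not isolated)
Conditions: MnO2, CH2Cl2, 0 °C, filtration; Rh2(PTAD)4 (1 mol%; enantiomer chosen to give 9), CH2Cl2, −20 °C → rt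
Reagents that add atoms: none
Why: MnO2 dehydrogenates the hydrazone to diazoalkane 8, and the chiral dirhodium carboxylate forms a donor/donor carbene that undergoes enantioselective intramolecular 1,5-C–H insertion into the OCH2Ar bond; the catalyst sets C3 (S), and the aryl groups end cis, which step 5 corrects.

Step 5
Reactants: 9 (2R,3S)-4-bromo-3-(3,5-dimethoxyphenyl)-6-methoxy-2-(4-methoxyphenyl)-2,3-dihydro-1-benzofuran
Product: 10 5-[(2S,3S)-4-bromo-6-hydroxy-2-(4-hydroxyphenyl)-2,3-dihydro-1-benzofuran-3-yl]benzene-1,3-diol (2,3-trans)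
Conditions: BBr3 (excess), CH2Cl2, −78 °C → rt; MeOH/H2O quench
Reagents that add atoms: none
Why: Lewis-acid ether cleavage removes the four methyl groups, and reversible ionisation of the benzylic C2–O bond (p-oxybenzyl cation or quinone methide) should equilibrate C2 to the more stable trans isomer while C3 is untouched.

Step 6
Reactants: 10 5-[(2S,3S)-4-bromo-6-hydroxy-2-(4-hydroxyphenyl)-2,3-dihydro-1-benzofuran-3-yl]benzene-1,3-diol; 11 potassium vinyltrifluoroborate
Product: 12 5-[(2S,3S)-4-ethenyl-6-hydroxy-2-(4-hydroxyphenyl)-2,3-dihydro-1-benzofuran-3-yl]benzene-1,3-diol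
Conditions: PdCl2(dppf) (5 mol%), Et3N, n-PrOH/H2O, 90 °C, degassed
Reagents that add atoms: potassium vinyltrifluoroborate (compound 11), [K+].C=C[B-](F)(F)F
Why: Suzuki–Miyaura vinylation with an amine base tolerates free phenols, and the bromide is meta to the oxygens and so not deactivated by a para phenoxide.

Step 7
Reactants: 13 5-bromo-2-hydroxybenzonitrile; 5 4-methoxybenzyl chloride
Product: 14 5-bromo-2-[(4-methoxyphenyl)methoxy]benzonitrile
Conditions: K2CO3, DMF, 50 °C
Reagents that add atoms: 4-methoxybenzyl chloride (compound 5), COc1ccc(CCl)cc1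
Why: Williamson etherification of an acidic cyanophenol.

Step 8
Reactants: 14 5-bromo-2-[(4-methoxyphenyl)methoxy]benzonitrile; 15 (3,5-dimethoxyphenyl)magnesium chloride
Product: 17 {5-bromo-2-[(4-methoxyphenyl)methoxy]phenyl}(3,5-dimethoxyphenyl)methanone, via magnesium ketimide 16 (not isolated)
Conditions: THF, 60 °C; then 2 M aq. HCl, rt
Reagents that add atoms: (3,5-dimethoxyphenyl)magnesium chloride (compound 15), COc1cc([Mg]Cl)cc(OC)c1; water, O
Why: Grignard addition to a nitrile stops at the N-magnesio ketimine (no over-addition), which dilute acid hydrolyses to the diaryl ketone; an arylmagnesium chloride does not exchange with the aryl bromide.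

Step 9
Reactants: 17 {5-bromo-2-[(4-methoxyphenyl)methoxy]phenyl}(3,5-dimethoxyphenyl)methanone
Product: 18 hydrazone of 17
Conditions: N2H4·H2O (excess), AcOH (cat.), EtOH, 80 °C
Reagents that add atoms: hydrazine (as monohydrate), NN
Why: Standard hydrazone condensation of a 2-alkoxybenzophenone.

Step 10
Reactants: 18 hydrazone of 17
Product: 20 (2S,3R)-5-bromo-3-(3,5-dimethoxyphenyl)-2-(4-methoxyphenyl)-2,3-dihydro-1-benzofuran (2,3-cis), via diaryldiazomethane 19 (not isolated)
Conditions: MnO2, CH2Cl2, 0 °C, filtration; Rh2(R-PTAD)4 (1 mol%), CH2Cl2, −20 °C → rt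
Reagents that add atoms: none
Why: The same donor/donor carbene 1,5-C–H insertion with Rh2(R-PTAD)4 sets C3 (R), the future Cc; the ring oxygen–Ca bond is a temporary bond, so the C2 configuration is irrelevant because step 13 ionises it.

Step 11
Reactants: 20 (2S,3R)-5-bromo-3-(3,5-dimethoxyphenyl)-2-(4-methoxyphenyl)-2,3-dihydro-1-benzofuran
Product: 21 (2S,3S)-5-bromo-3-(2-iodo-3,5-dimethoxyphenyl)-2-(4-methoxyphenyl)-2,3-dihydro-1-benzofuran (2,3-cis; the C3 descriptor changes by priority only)
Conditions: NIS (1.05 equiv), MeCN, 0 °C, dark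
Reagents that add atoms: N-iodosuccinimide, O=C1CCC(=O)N1I
Why: Electrophilic aromatic iodination should go to the most electron-rich ring (ring B) at the position para to one methoxy group and ortho to the other; the two such positions are equivalent.

Step 12
Reactants: 21 (2S,3S)-5-bromo-3-(2-iodo-3,5-dimethoxyphenyl)-2-(4-methoxyphenyl)-2,3-dihydro-1-benzofuran; 22 N,3,5-trimethoxy-N-methylbenzamide
Product: 25 {2-[(2S,3R)-5-bromo-2-(4-methoxyphenyl)-2,3-dihydro-1-benzofuran-3-yl]-4,6-dimethoxyphenyl}(3,5-dimethoxyphenyl)methanone, via aryllithium 23 (not isolated), via lithium hemiaminal 24 (not isolated)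
Conditions: n-BuLi (1.05 equiv), THF, −78 °C; then 22, −78 °C → rt; aq. NH4Cl
Reagents that add atoms: N,3,5-trimethoxy-N-methylbenzamide (compound 22), COc1cc(cc(OC)c1)C(=O)N(C)OC
Why: Iodine–lithium exchange is much faster than bromine–lithium exchange at −78 °C, and the Weinreb ketone synthesis stops at the chelated adduct 24, so the ring B–CO–ring A ketone (future Cb) forms without over-addition.

Step 13
Reactants: 25 {2-[(2S,3R)-5-bromo-2-(4-methoxyphenyl)-2,3-dihydro-1-benzofuran-3-yl]-4,6-dimethoxyphenyl}(3,5-dimethoxyphenyl)methanone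
Product: 26 (10R,11S)-10-(5-bromo-2-hydroxyphenyl)-1,3,6,8-tetramethoxy-11-(4-methoxyphenyl)-10,11-dihydro-5H-dibenzo[a,d][7]annulen-5-one
Conditions: TfOH (20 mol%), HFIP/CH2Cl2, 0 °C → rt
Reagents that add atoms: none
Why: Acid ionises the benzylic C2–O bond of the temporary dihydrofuran (p-methoxybenzyl cation, ring C phenol as leaving group), and ring A, at its position ortho/para to two methoxy groups, traps the cation in a seven-membered Friedel–Crafts alkylation; Cc is not involved and directs Ca so that the two aryl groups end trans (anti approach in the ring-forming transition state, and the reversible alkylation lets the trans isomer accumulate).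

Step 14
Reactants: 26 (10R,11S)-10-(5-bromo-2-hydroxyphenyl)-1,3,6,8-tetramethoxy-11-(4-methoxyphenyl)-10,11-dihydro-5H-dibenzo[a,d][7]annulen-5-one
Product: 27 (10R,11S)-10-(5-bromo-2-methoxyphenyl)-1,3,6,8-tetramethoxy-11-(4-methoxyphenyl)-10,11-dihydro-5H-dibenzo[a,d][7]annulen-5-one
Conditions: MeI, K2CO3, acetone, 50 °C
Reagents that add atoms: iodomethane, CI
Why: Williamson methylation caps the liberated ring C phenol so that only one phenol is present after the next step.

Step 15
Reactants: 27 (10R,11S)-10-(5-bromo-2-methoxyphenyl)-1,3,6,8-tetramethoxy-11-(4-methoxyphenyl)-10,11-dihydro-5H-dibenzo[a,d][7]annulen-5-one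
Product: 28 (10R,11S)-10-(5-bromo-2-methoxyphenyl)-6-hydroxy-1,3,8-trimethoxy-11-(4-methoxyphenyl)-10,11-dihydro-5H-dibenzo[a,d][7]annulen-5-one
Conditions: BCl3 (1.5 equiv), CH2Cl2, −78 → 0 °C
Reagents that add atoms: none
Why: Chelation-controlled demethylation removes only the C6 methyl ether, the single methoxy group ortho to the ketone, which is the ring B oxygen of the future dihydrofuran.

Step 16
Reactants: 28 (10R,11S)-10-(5-bromo-2-methoxyphenyl)-6-hydroxy-1,3,8-trimethoxy-11-(4-methoxyphenyl)-10,11-dihydro-5H-dibenzo[a,d][7]annulen-5-one; 5 4-methoxybenzyl chloride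
Product: 29 (10R,11S)-10-(5-bromo-2-methoxyphenyl)-1,3,8-trimethoxy-6-[(4-methoxyphenyl)methoxy]-11-(4-methoxyphenyl)-10,11-dihydro-5H-dibenzo[a,d][7]annulen-5-one
Conditions: K2CO3, NaI (cat.), DMF, 60 °C
Reagents that add atoms: 4-methoxybenzyl chloride (compound 5), COc1ccc(CCl)cc1
Why: Williamson etherification places the O–CH2–(4-methoxyphenyl) group (future Cd and its aryl group) ortho to the ketone.

Step 17
Reactants: 29 (10R,11S)-10-(5-bromo-2-methoxyphenyl)-1,3,8-trimethoxy-6-[(4-methoxyphenyl)methoxy]-11-(4-methoxyphenyl)-10,11-dihydro-5H-dibenzo[a,d][7]annulen-5-one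
Product: 30 hydrazone of 29
Conditions: N2H4·H2O (excess), AcOH (cat.), n-BuOH, 110 °C
Reagents that add atoms: hydrazine (as monohydrate), NN
Why: Hydrazone condensation of a dibenzosuberone-type ketone that has only one ortho substituent; ethers and aryl bromide are inert.

Step 18
Reactants: 30 hydrazone of 29
Product: 32 hexa-O-methyl bromo tetracycle with cis-dihydrofuran (Ca S; Cc R; Cb S; Cd R), via cyclic diaryldiazomethane 31 (not isolated)
Conditions: MnO2, CH2Cl2, 0 °C, filtration; slow addition to Rh2(PTAD)4 (2 mol%; matched enantiomer), CH2Cl2 (high dilution), −20 °C → rt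
Reagents that add atoms: none
Why: MnO2 dehydrogenates the hydrazone to the diaryldiazoalkane 31, which the dirhodium carboxylate converts into a donor/donor carbene at the former carbonyl carbon; this inserts into the benzylic C–H bond of the ortho ArO–CH2–Ar group through a concerted, hydride-transfer-like three-centre transition state. The closest known reaction type is the dirhodium-catalysed enantioselective intramolecular C–H insertion of diaryl carbenes from 2-(benzyloxy)benzophenone hydrazones, which gives cis-2,3-diaryl-2,3-dihydrobenzofurans. The dihydrofuran closes by 1,5-C–H insertion, forming the Cb–Cd bond in a five-membered ring through the existing aryl C–O bond. Cb is controlled by the substrate: in the reacting geometry ring A and the metal lie on opposite faces of ring B, and the pseudo-axial substituent on Cc points at the metal face, so only the conformer with Cc–H axial and ring C pseudo-equatorial can react, which places Cb–H syn to Cc–H as in the target, and the catalyst antipode is chosen to match. Cd follows from the transition state, in which the anisyl group turns away from the carboxylate wall of the catalyst and ends cis to ring A (the kinetic cis isomer, corrected in step 19). The step needs 1,5-insertion to beat azine formation, arene addition and 1,2-shift: the carbene carbon has no beta hydrogen, the only C–H bond within reach that is activated by both oxygen and a p-anisyl group is the OCH2Ar bond, and slow addition at high dilution suppresses dimerisation.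

Step 19
Reactants: 32 hexa-O-methyl bromo tetracycle with cis-dihydrofuran
Product: 33 bromo hexaphenol tetracycle with trans-dihydrofuran (Ca S; Cc R; Cb S; Cd S)
Conditions: BBr3 (excess), CH2Cl2, −78 °C → rt; MeOH/H2O quench
Reagents that add atoms: none
Why: Lewis-acid ether cleavage removes six methyl groups, and reversible ionisation of the benzylic Cd–O bond should epimerise Cd to the more stable trans isomer while Cb, Ca and Cc are untouched; it is done here because no acid-sensitive stilbene is yet present.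

Step 20
Reactants: 33 bromo hexaphenol tetracycle; 12 5-[(2S,3S)-4-ethenyl-6-hydroxy-2-(4-hydroxyphenyl)-2,3-dihydro-1-benzofuran-3-yl]benzene-1,3-diol
Product: 34 (E)-isomer of the target
Conditions: Pd(OAc)2 (10 mol%), P(o-tol)3 (20 mol%), Et3N, DMF, 100 °C, degassed
Reagents that add atoms: compound 12, C=Cc1cc(O)cc2c1[C@H](c1cc(O)cc(O)c1)[C@@H](c1ccc(O)cc1)O2
Why: The Heck reaction of bromophenols with styrenes under classical phosphine conditions tolerates free phenols, and syn-insertion followed by syn-beta-hydride elimination gives the E-stilbene without acid.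

Step 21
Reactants: 34 (E)-isomer of the target
Product: 35 target CNP0266373.3 (Z-olefin)
Conditions: hν (365 nm LED), degassed MeOH, rt; preparative reversed-phase HPLC
Reagents that add atoms: none
Why: Photochemical E→Z isomerisation of a hydroxystilbene should give a photostationary state rich in the Z isomer, because the twisted Z isomer absorbs far less at 365 nm; no acid or base is present, so all six stereocentres are untouched.

**Compound list**

1 | 1-bromo-3,5-dimethoxybenzene | COc1cc(Br)cc(OC)c1 | starting material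
2 | 3,5-dimethoxybenzoyl chloride | COc1cc(cc(OC)c1)C(Cl)=O | starting material
3 | (2-bromo-4,6-dimethoxyphenyl)(3,5-dimethoxyphenyl)methanone | COc1cc(OC)cc(c1)C(=O)c1c(Br)cc(OC)cc1OC | intermediate
4 | (2-bromo-6-hydroxy-4-methoxyphenyl)(3,5-dimethoxyphenyl)methanone | COc1cc(OC)cc(c1)C(=O)c1c(Br)cc(OC)cc1O | intermediate
5 | 4-methoxybenzyl chloride | COc1ccc(CCl)cc1 | starting material
6 | {2-bromo-4-methoxy-6-[(4-methoxyphenyl)methoxy]phenyl}(3,5-dimethoxyphenyl)methanone | COc1ccc(COc2cc(OC)cc(Br)c2C(=O)c2cc(OC)cc(OC)c2)cc1 | intermediate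
7 | hydrazone of 6 | COc1ccc(COc2cc(OC)cc(Br)c2C(=NN)c2cc(OC)cc(OC)c2)cc1 | intermediate
8 | 1-bromo-2-[diazo(3,5-dimethoxyphenyl)methyl]-5-methoxy-3-[(4-methoxyphenyl)methoxy]benzene | COc1ccc(COc2cc(OC)cc(Br)c2C(=[N+]=[N-])c2cc(OC)cc(OC)c2)cc1 | intermediate
9 | (2R,3S)-4-bromo-3-(3,5-dimethoxyphenyl)-6-methoxy-2-(4-methoxyphenyl)-2,3-dihydro-1-benzofuran (cis) | Brc1cc(OC)cc2c1[C@H](c1cc(OC)cc(OC)c1)[C@H](c1ccc(OC)cc1)O2 | intermediate
10 | 5-[(2S,3S)-4-bromo-6-hydroxy-2-(4-hydroxyphenyl)-2,3-dihydro-1-benzofuran-3-yl]benzene-1,3-diol (trans) | Brc1cc(O)cc2c1[C@H](c1cc(O)cc(O)c1)[C@@H](c1ccc(O)cc1)O2 | intermediate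
11 | potassium vinyltrifluoroborate | [K+].C=C[B-](F)(F)F | starting material
12 | 5-[(2S,3S)-4-ethenyl-6-hydroxy-2-(4-hydroxyphenyl)-2,3-dihydro-1-benzofuran-3-yl]benzene-1,3-diol | C=Cc1cc(O)cc2c1[C@H](c1cc(O)cc(O)c1)[C@@H](c1ccc(O)cc1)O2 | intermediate
13 | 5-bromo-2-hydroxybenzonitrile | N#Cc1cc(Br)ccc1O | starting material
14 | 5-bromo-2-[(4-methoxyphenyl)methoxy]benzonitrile | COc1ccc(COc2ccc(Br)cc2C#N)cc1 | intermediate
15 | (3,5-dimethoxyphenyl)magnesium chloride (THF solution) | COc1cc([Mg]Cl)cc(OC)c1 | starting material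
16 | N-chloromagnesio ketimine from 14 and 15 | COc1ccc(COc2ccc(Br)cc2C(=N[Mg]Cl)c2cc(OC)cc(OC)c2)cc1 | intermediate
17 | {5-bromo-2-[(4-methoxyphenyl)methoxy]phenyl}(3,5-dimethoxyphenyl)methanone | COc1ccc(COc2ccc(Br)cc2C(=O)c2cc(OC)cc(OC)c2)cc1 | intermediate
18 | hydrazone of 17 | COc1ccc(COc2ccc(Br)cc2C(=NN)c2cc(OC)cc(OC)c2)cc1 | intermediate
19 | 4-bromo-2-[diazo(3,5-dimethoxyphenyl)methyl]-1-[(4-methoxyphenyl)methoxy]benzene | COc1ccc(COc2ccc(Br)cc2C(=[N+]=[N-])c2cc(OC)cc(OC)c2)cc1 | intermediate
20 | (2S,3R)-5-bromo-3-(3,5-dimethoxyphenyl)-2-(4-methoxyphenyl)-2,3-dihydro-1-benzofuran (cis; temporary ring) | COc1ccc([C@H]2Oc3ccc(Br)cc3[C@H]2c2cc(OC)cc(OC)c2)cc1 | intermediate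
21 | (2S,3S)-5-bromo-3-(2-iodo-3,5-dimethoxyphenyl)-2-(4-methoxyphenyl)-2,3-dihydro-1-benzofuran (cis) | COc1ccc([C@H]2Oc3ccc(Br)cc3[C@H]2c2cc(OC)cc(OC)c2I)cc1 | intermediate
22 | N,3,5-trimethoxy-N-methylbenzamide | COc1cc(cc(OC)c1)C(=O)N(C)OC | starting material
23 | aryllithium from 21 (lithium in place of iodine) | COc1ccc([C@H]2Oc3ccc(Br)cc3[C@H]2c2cc(OC)cc(OC)c2[Li])cc1 | intermediate
24 | lithium hemiaminal adduct of 23 and 22 | COc1ccc([C@H]2Oc3ccc(Br)cc3[C@H]2c2cc(OC)cc(OC)c2C(O[Li])(N(C)OC)c2cc(OC)cc(OC)c2)cc1 | intermediate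
25 | {2-[(2S,3R)-5-bromo-2-(4-methoxyphenyl)-2,3-dihydro-1-benzofuran-3-yl]-4,6-dimethoxyphenyl}(3,5-dimethoxyphenyl)methanone | COc1ccc([C@H]2Oc3ccc(Br)cc3[C@H]2c2cc(OC)cc(OC)c2C(=O)c2cc(OC)cc(OC)c2)cc1 | intermediate
26 | (10R,11S)-10-(5-bromo-2-hydroxyphenyl)-1,3,6,8-tetramethoxy-11-(4-methoxyphenyl)-10,11-dihydro-5H-dibenzo[a,d][7]annulen-5-one | COc1ccc([C@H]2c3c(OC)cc(OC)cc3C(=O)c3c(OC)cc(OC)cc3[C@@H]2c2cc(Br)ccc2O)cc1 | intermediate
27 | (10R,11S)-10-(5-bromo-2-methoxyphenyl)-1,3,6,8-tetramethoxy-11-(4-methoxyphenyl)-10,11-dihydro-5H-dibenzo[a,d][7]annulen-5-one | COc1ccc([C@H]2c3c(OC)cc(OC)cc3C(=O)c3c(OC)cc(OC)cc3[C@@H]2c2cc(Br)ccc2OC)cc1 | intermediate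
28 | (10R,11S)-10-(5-bromo-2-methoxyphenyl)-6-hydroxy-1,3,8-trimethoxy-11-(4-methoxyphenyl)-10,11-dihydro-5H-dibenzo[a,d][7]annulen-5-one | COc1ccc([C@H]2c3c(OC)cc(OC)cc3C(=O)c3c(O)cc(OC)cc3[C@@H]2c2cc(Br)ccc2OC)cc1 | intermediate
29 | (10R,11S)-10-(5-bromo-2-methoxyphenyl)-1,3,8-trimethoxy-6-[(4-methoxyphenyl)methoxy]-11-(4-methoxyphenyl)-10,11-dihydro-5H-dibenzo[a,d][7]annulen-5-one | COc1ccc([C@H]2c3c(OC)cc(OC)cc3C(=O)c3c(OCc4ccc(OC)cc4)cc(OC)cc3[C@@H]2c2cc(Br)ccc2OC)cc1 | intermediate
30 | hydrazone of 29 | COc1ccc([C@H]2c3c(OC)cc(OC)cc3C(=NN)c3c(OCc4ccc(OC)cc4)cc(OC)cc3[C@@H]2c2cc(Br)ccc2OC)cc1 | intermediate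
31 | (10R,11S)-10-(5-bromo-2-methoxyphenyl)-5-diazo-1,3,8-trimethoxy-6-[(4-methoxyphenyl)methoxy]-11-(4-methoxyphenyl)-10,11-dihydro-5H-dibenzo[a,d][7]annulene | COc1ccc([C@H]2c3c(OC)cc(OC)cc3C(=[N+]=[N-])c3c(OCc4ccc(OC)cc4)cc(OC)cc3[C@@H]2c2cc(Br)ccc2OC)cc1 | intermediate
32 | hexa-O-methyl bromo tetracycle: seven-membered ring fused to rings A and B, dihydrofuran fused to ring B, Cd aryl cis to ring A (Ca S, Cc R, Cb S, Cd R) | COc1ccc([C@H]2c3c(OC)cc(OC)cc3[C@H]3c4c(cc(OC)cc4[C@@H]2c2cc(Br)ccc2OC)O[C@H]3c2ccc(OC)cc2)cc1 | intermediate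
33 | bromo hexaphenol tetracycle with trans-dihydrofuran (Ca S, Cc R, Cb S, Cd S); ring C is 5-bromo-2-hydroxyphenyl | Oc1ccc([C@H]2c3c(O)cc(O)cc3[C@H]3c4c(cc(O)cc4[C@@H]2c2cc(Br)ccc2O)O[C@@H]3c2ccc(O)cc2)cc1 | intermediate
34 | (E)-isomer of the target (E-stilbene between ring C and ring D) | Oc1ccc([C@H]2c3c(O)cc(O)cc3[C@H]3c4c(cc(O)cc4[C@@H]2c2cc(/C=C/c4cc(O)cc5c4[C@H](c4cc(O)cc(O)c4)[C@@H](c4ccc(O)cc4)O5)ccc2O)O[C@@H]3c2ccc(O)cc2)cc1 | intermediate
35 | CNP0266373.3 (Z-stilbene; Ca S, Cc R, Cb S, Cd S; east 2S,3S) | Oc1ccc([C@H]2c3c(O)cc(O)cc3[C@H]3c4c(cc(O)cc4[C@@H]2c2cc(/C=C\c4cc(O)cc5c4[C@H](c4cc(O)cc(O)c4)[C@@H](c4ccc(O)cc4)O5)ccc2O)O[C@@H]3c2ccc(O)cc2)cc1 | target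

**Summary**

Total step count: 21. Longest linear sequence: 15 steps (steps 7–21, from compound 13).

Three steps most likely to fail:

1. Step 18. What may go wrong: slow or incomplete diazo formation at the ring-embedded hindered ketone, azine formation in place of insertion, or approach of the carbene from the wrong face relative to Cc. Fallback (forms the O–Cd bond instead of the Cb–Cd bond): it sets out from 27 and comes back at 33. A Wittig reaction of 27 with Ph3P=CHOMe (from (methoxymethyl)triphenylphosphonium chloride and KHMDS) gives the enol ether F1. Aqueous HCl/THF gives the aldehyde F2, whose Cb epimers interconvert through the enol, so the isomer matching 33 can be enriched and separated. 4-Methoxyphenylmagnesium bromide adds to give the carbinol F3 (either carbinol epimer serves). BBr3 under the conditions of step 19 then cleaves all methyl ethers, ionises the p-oxybenzylic carbinol, and lets the ring B oxygen ortho to Cb close the trans-dihydrofuran (dehydrative oxa-cyclisation), giving 33 directly.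

2. Step 13. What may go wrong: recapture of the benzylic cation only by the phenol oxygen because ring A is deactivated by its carbonyl group, loss of the Cc proton from the cation (erosion of enantiopurity), or poor trans selectivity in the ring-forming transition state. Fallback (intermolecular alkylation first, ring closure by acylation): it sets out from 20 and comes back at 27. Acid opening of 20 (TfOH, HFIP) in the presence of commercial methyl 3,5-dimethoxybenzoate gives the open-chain Friedel–Crafts adduct F4, with anti selectivity expected from allylic-strain control in the acyclic cation. Methylation of the phenol (MeI, K2CO3) gives the ester F5 and saponification (LiOH) the acid F6. Intramolecular Friedel–Crafts acylation of ring B (TFAA, CH2Cl2) then closes the seven-membered ketone 27.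

3. Step 21 (together with step 20). What may go wrong: incomplete E→Z conversion at the photostationary state, photocyclisation of the Z-stilbene, or low conversion of the electron-rich bromophenol in the preceding Heck reaction. Fallback (Z-olefin by alkyne semihydrogenation): it sets out from 10 and 33 and comes back at 35. Sonogashira coupling of 10 with trimethylsilylacetylene (PdCl2(PPh3)2, CuI, Et3N, DMF) gives the silyl alkyne F7, and K2CO3/MeOH gives the terminal alkyne F8. A second Sonogashira coupling of F8 with 33 gives the diaryl alkyne F9. Lindlar semihydrogenation (Pd/CaCO3 poisoned with Pb(OAc)2, quinoline, H2, MeOH) then gives 35 by syn addition of hydrogen.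

Further compounds
F1 | step 18 | (10R,11S)-10-(5-bromo-2-methoxyphenyl)-1,3,6,8-tetramethoxy-5-(methoxymethylidene)-11-(4-methoxyphenyl)-10,11-dihydro-5H-dibenzo[a,d][7]annulene | COc1ccc([C@H]2c3c(OC)cc(OC)cc3C(=COC)c3c(OC)cc(OC)cc3[C@@H]2c2cc(Br)ccc2OC)cc1
F2 | step 18 | (5S,10R,11S)-10-(5-bromo-2-methoxyphenyl)-1,3,6,8-tetramethoxy-11-(4-methoxyphenyl)-10,11-dihydro-5H-dibenzo[a,d][7]annulene-5-carbaldehyde | COc1ccc([C@H]2c3c(OC)cc(OC)cc3[C@H](C=O)c3c(OC)cc(OC)cc3[C@@H]2c2cc(Br)ccc2OC)cc1
F3 | step 18 | [(5S,10R,11S)-10-(5-bromo-2-methoxyphenyl)-1,3,6,8-tetramethoxy-11-(4-methoxyphenyl)-10,11-dihydro-5H-dibenzo[a,d][7]annulen-5-yl](4-methoxyphenyl)methanol | COc1ccc([C@H]2c3c(OC)cc(OC)cc3[C@H](C(O)c3ccc(OC)cc3)c3c(OC)cc(OC)cc3[C@@H]2c2cc(Br)ccc2OC)cc1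
F4 | step 13 | methyl 2-[(1S,2R)-2-(5-bromo-2-hydroxyphenyl)-2-(3,5-dimethoxyphenyl)-1-(4-methoxyphenyl)ethyl]-3,5-dimethoxybenzoate | COc1ccc([C@H]([C@H](c2cc(OC)cc(OC)c2)c2cc(Br)ccc2O)c2c(OC)cc(OC)cc2C(=O)OC)cc1
F5 | step 13 | methyl 2-[(1S,2R)-2-(5-bromo-2-methoxyphenyl)-2-(3,5-dimethoxyphenyl)-1-(4-methoxyphenyl)ethyl]-3,5-dimethoxybenzoate | COc1ccc([C@H]([C@H](c2cc(OC)cc(OC)c2)c2cc(Br)ccc2OC)c2c(OC)cc(OC)cc2C(=O)OC)cc1
F6 | step 13 | 2-[(1S,2R)-2-(5-bromo-2-methoxyphenyl)-2-(3,5-dimethoxyphenyl)-1-(4-methoxyphenyl)ethyl]-3,5-dimethoxybenzoic acid | COc1ccc([C@H]([C@H](c2cc(OC)cc(OC)c2)c2cc(Br)ccc2OC)c2c(OC)cc(OC)cc2C(=O)O)cc1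
F7 | step 21 | 5-[(2S,3S)-6-hydroxy-2-(4-hydroxyphenyl)-4-[(trimethylsilyl)ethynyl]-2,3-dihydro-1-benzofuran-3-yl]benzene-1,3-diol | C[Si](C)(C)C#Cc1cc(O)cc2c1[C@H](c1cc(O)cc(O)c1)[C@@H](c1ccc(O)cc1)O2
F8 | step 21 | 5-[(2S,3S)-4-ethynyl-6-hydroxy-2-(4-hydroxyphenyl)-2,3-dihydro-1-benzofuran-3-yl]benzene-1,3-diol | C#Cc1cc(O)cc2c1[C@H](c1cc(O)cc(O)c1)[C@@H](c1ccc(O)cc1)O2
F9 | step 21 | alkyne analogue of the target (C≡C in place of the olefin between ring C and ring D) | Oc1ccc([C@H]2c3c(O)cc(O)cc3[C@H]3c4c(cc(O)cc4[C@@H]2c2cc(C#Cc4cc(O)cc5c4[C@H](c4cc(O)cc(O)c4)[C@@H](c4ccc(O)cc4)O5)ccc2O)O[C@@H]3c2ccc(O)cc2)cc1
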